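Remark on the chemistry: the SMILES of the target describes the centrosymmetric (meso) diastereomer, so the target is achiral and every chiral intermediate is meant as the racemate (one enantiomer is drawn).

## Analysis of the target

The target 15 (C18H16O8) is a cage built on a central cyclohexane-1,4-dione (ring C) whose carbons run Cq–C(=O)–C(OH) twice round the ring. Each ring-C ketone is the one-carbon bridge of a bicyclo[3.3.1]nonane: a three-carbon enone unit, C(alkene)=C(CH3)–C(=O), spans the Cq and the C(OH) that flank that ketone and closes ring A on one side and ring B on the other. In each half a CH2–O–CH2 link between Cq and the neighbouring alkene carbon adds a tetrahydrofuran. The four stereocentres (two Cq, two C(OH)) are all bridgeheads: within one half they are locked cis by the three-atom bridge, and the two bridges lie on opposite faces of ring C. The molecule therefore has a centre of symmetry, needs no absolute stereocontrol, and its only free stereochemical variable is the face of ring C taken by the second bridge. Sensitive features are the non-enolisable β-diketone arrays at each C(OH) (retro-Claisen cleavage by nucleophiles), the tertiary α-ketols (acyl shift under base) and the enones with an allylic ether CH2 in the γ-position. The difficulty lies in two pairs of adjacent fully substituted carbons (Cq next to C(OH)) and in closing two bridges across an already substituted six-membered ring. The strategy rests on one regularity of rings A and B: the enone carbonyl carbon sits between the methyl-bearing alkene carbon and C(OH), while the other alkene carbon is bonded to Cq directly and again through CH2–O–CH2. Read backwards, ring A with its tetrahydrofuran is a ring-C ketone with a but-2-ynyl ether on one α-carbon and a CH2 on the other, plus one molecule of CO.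

## Retrosynthetic reasoning

The two C–O bonds of the tertiary carbinols are cut first, taking 15 back to the bis-deoxy cage 13. Each C(OH) is a bridgehead flanked by two carbonyl groups, so a substituent can only enter where the hydrogen was and oxygenation of 13 cannot disturb the configuration. Free α-ketols also need not be carried through the metal-mediated steps. The forward reaction has to remove two non-enolisable bridgehead protons (dimetalated species 14) and deliver electrophilic oxygen to the carbanions.

In 13, ring B is opened at three bonds: Cq–C(alkene), C(CH3)(alkene)–C(=O) and C(=O)–CH(bridgehead). The first cut also opens the second tetrahydrofuran, and the carbonyl carbon leaves as 8. What remains is triketone 11, whose free ring-C ketone has a but-2-ynyloxymethyl group on one α-carbon and a CH2 on the other. No other set of cuts removes a carbocycle, an ether ring and two stereocentres while leaving so simple a side chain. In the forward sense (through silyl enol ether 12) the arm-bearing α-carbon and the metal must add to the same side of the alkyne, 8 must insert, and the acyl group must close onto the CH2 across the ketone, all on the face of ring C opposite ring A.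

The ring-C ketone of 11 is traced back to the dioxolane of 10. The mask is needed one step earlier: with both ring-C ketones free, the acyl group formed in the first annulation could also reach the CH2 next to its own Cq through a five-membered ring, and the first bridge would not yet be in place to steer the second.

The same three bonds are cut in ring A of 10, which gives monoketal 7 and a second molecule of 8; the first tetrahydrofuran opens with them. The route stands on this disconnection: it removes two rings, three skeletal bonds and two stereocentres at once and leaves a cyclohexanone whose only functional groups are two identical ether arms and a ketal. The forward reaction has to start from the enolate on the arm-bearing side of the ketone, which silyl enol ether 9 fixes. This is necessary because the CH2 on the other side also has an alkyne, that of the neighbouring arm, within reach of a six-membered closure.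

7 arises by unmasking one of the two equivalent ketals of the centrosymmetric bis-ketal 6; the forward step has to stop after the first hydrolysis.

Both propargylic C–O bonds of 6 are cut to diol 4 and two molecules of 5. The ether oxygen of each future tetrahydrofuran is thus already attached to ring C, and the four carbons of 5 supply the two alkene carbons, the methyl group and the ring CH2.

4 comes from diester 3 by reduction of the ester groups, and 3 from 1 and 2 by ketalisation. 1 is chosen because it is ring C in finished form: both carbonyl carbons and, on the 1,4-related carbons between them, the two one-carbon arms at the ester oxidation level.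

## Alternatives that were turned down

Alternative 1: ring C is cut at its two Cq–C(=O) bonds into two identical four-carbon halves, each of which is dimethyl (S)-malate A1.
- Forward key step: the doubly deprotonated hydroxy ester (alkoxide plus ester enolate, strong amide base) would condense head to tail with a second molecule. Each enolate carbon attacks the ester next to the alkoxide of its partner, and two Claisen condensations close ring C as the dienol A2.
- For it: A2 holds both ring-C carbonyls, both future C(OH) carbons already oxygenated and both one-carbon arms (as esters on the future Cq), from a cheap C4 compound in one step. The late bridgehead oxygenation of the chosen route (step 8) would disappear; on that point this alternative is the stronger one.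
- Against it: the enolate of A1 has an alkoxide in the β-position and the ester to be attacked is deactivated by the neighbouring alkoxide, so elimination to the fumarate competes with a sluggish condensation. A2 can lose two molecules of water and become an aromatic dihydroxyterephthalate. The chirality of A1 buys nothing: the target is achiral, two (S) halves place the hydroxyls of A2 cis whereas 15 has them trans, and each carbinol carbon is planarised anyway when it is later acylated through its enol.
- Comparison: A2 is ring C only. Rings A and B and both tetrahydrofurans remain, and every C–C(=O) bond to an enone would then have to be made at a carbon that already carries a protected hydroxyl. The chosen strategy gives up the early oxygen but makes the six bridging bonds in two operations from a stable ring C.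

Alternative 2: each enone ring is cut at its Cq–C(alkene) bond, with the C(=O)–C(OR) bond already in place. The substrate is the ring-C diketone A3, which has a 3-chloro-2-methylbut-2-enoyl group (protected hydroxymethyl on the chlorinated carbon) on each methoxymethyl-protected carbinol carbon and a benzyloxymethyl group on each CH.
- Forward key step: both ring-C ketones are silylated towards the CH, and a Lewis acid lets each enol carbon add to the chlorine-bearing alkene carbon and expel chloride. Two 6-endo closures give the protected cage A4.
- For it: every bond is formed by a reaction type with ample precedent (enolate acylation, conjugate addition–elimination). The alkene geometry is irrelevant because the double bond is re-formed inside the six-membered ring. The competing five-membered closure is 5-endo and disfavoured, so both rings can close in one step, and the bridgehead oxygens are present from the start. In precedent and in the oxygenation question it is stronger than the chosen strategy.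
- Against it: A3 is heavily loaded (six protecting groups, two vinyl chlorides, two fully substituted acylated carbons that are themselves non-enolisable β-dicarbonyl centres open to retro-Claisen cleavage while they are made). The key step joins a tertiary enol carbon to a tetrasubstituted alkene carbon next to a fully substituted C(OR), the most congested bond of the molecule, under a chloride Lewis acid that methoxymethyl ethers tolerate poorly. A4 still lacks both tetrahydrofurans, so removal of six groups and two cycloetherifications follow.
- Comparison: the chosen route reaches its precursor in four steps with no protecting group other than the ketal and forms each tetrahydrofuran in the same step as its enone ring. Its price is a key step without direct precedent.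

Alternative 3: the bonds cut are the two C(=O)–CH(bridgehead) bonds of the enones. The retron is the 1,3-acyl shift of an enol ester, which leads back to the bis(enol lactone) A5, where each unsaturated acyl group sits on the enol oxygen of the neighbouring ring-C carbonyl while still attached to Cq.
- Forward key step: irradiation would move each acyl carbon from oxygen to the enol carbon and give A6, which is the same compound as 13.
- For it: the photochemical 1,3-acyl shift of enol esters is a known reaction and delivers the acyl group to the enol carbon on the face on which it is held. It turns O-acylation, the side reaction most to be feared in the chosen key step, into the planned path; on C- versus O-acylation it is the stronger design, and it needs no transition metal.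
- Against it: A5 must first be made, and it already contains the Cq–C(alkene) bond, the tetrahydrofuran and the acyl group cis to Cq on a tetrasubstituted alkene. The hardest bond of each half and the alkene geometry are thus left to an earlier, unspecified sequence. The shift runs through an acyl/oxyallyl radical pair with decarbonylation and ketene formation as competitors, and it must succeed twice in one molecule. A6 contains β,γ-unsaturated ketone and enedione chromophores that invite secondary photoreactions.
- Comparison: since A6 is 13, this alternative also ends before the bridgehead oxygenation and gains nothing there. The chosen strategy makes the Cq–C bond, brings in the carbonyl carbon and acylates in one operation from an alkyne.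

Key step: step 5

## Route

Step 1
Reactants: 1 dimethyl succinylsuccinate (dimethyl 2,5-dihydroxycyclohexa-1,4-diene-1,4-dicarboxylate); 2 ethylene glycol
Product: 3 trans-dimethyl 1,4,9,12-tetraoxadispiro[4.2.4.2]tetradecane-6,13-dicarboxylate (bis(ethylene ketal) of dimethyl 2,5-dioxocyclohexane-1,4-dicarboxylate; meso)
Conditions: HOCH2CH2OH (excess), TsOH·H2O (cat.), toluene, reflux, Dean–Stark
Reagents that add atoms: ethylene glycol (2), OCCO
Why: Acid-catalysed ketalisation of both enolised β-keto ester carbonyls with azeotropic removal of water; the ester-bearing centres equilibrate under these conditions towards the diequatorial trans isomer, and their configuration has no bearing on the target because both carbons are planarised later (steps 5 and 7).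

Step 2
Reactants: 3 trans-bis-ketal diester
Product: 4 trans-6,13-bis(hydroxymethyl)-1,4,9,12-tetraoxadispiro[4.2.4.2]tetradecane (meso diol)
Conditions: LiAlH4, THF, 0 °C → rt; H2O, aq. NaOH work-up
Reagents that add atoms: none
Why: Hydride reduction of both esters to primary alcohols; the dioxolanes are inert to LiAlH4 and the ring stereocentres are not touched.

Step 3
Reactants: 4 meso diol; 5 1-bromobut-2-yne
Product: 6 trans-6,13-bis[(but-2-yn-1-yloxy)methyl]-1,4,9,12-tetraoxadispiro[4.2.4.2]tetradecane (meso)
Conditions: NaH (2.4 equiv), 5 (2.4 equiv), n-Bu4NI (cat.), THF–DMF, 0 °C → rt
Reagents that add atoms: 1-bromobut-2-yne (5), CC#CCBr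
Why: Williamson etherification (SN2 at the propargylic bromide) of both alkoxides; 4 has no enolisable or base-labile group.

Step 4
Reactants: 6 meso bis-ether bis-ketal
Product: 7 trans-6,9-bis[(but-2-yn-1-yloxy)methyl]-1,4-dioxaspiro[4.5]decan-8-one (racemic mono-ketal of the 2,5-disubstituted cyclohexane-1,4-dione)
Conditions: 1 M HCl (aq), THF, 0 °C → rt, run to partial conversion; recovered 6 recycled
Reagents that add atoms: water, O
Why: Acid hydrolysis of one dioxolane; the first free carbonyl is expected to retard ionisation of the remaining ketal through its dipole, which lets the reaction be held at the mono-ketone, and the centre next to the new ketone stays equatorial (trans) under the equilibrating conditions.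

Step 5
Reactants: 7 racemic mono-ketal ketone; 8 carbon monoxide
Product: 10 ring A annulation product (racemic bicyclo[3.3.1]non-3-ene-2,9-dione with 3-methyl; CH2–O–CH2 joining C4 to bridgehead C5 as a tetrahydrofuran; C7 ethylene ketal; equatorial (but-2-yn-1-yloxy)methyl on C8), via more substituted trimethylsilyl enol ether 9 (not isolated)
Conditions: TMSCl, Et3N, DMF, 80 °C; volatiles removed, pentane filtration; then Pd(OAc)2 (10 mol %), 1,4-benzoquinone (1.5 equiv), CO (1 atm), MeCN–DMSO (9:1), 4 Å MS, rt → 45 °C
Reagents that add atoms: carbon monoxide (8), [C-]#[O+]
Why: Proposed new method: thermodynamic silylation gives the more substituted enol ether 9, which hands its enolate to Pd(OAc)2 by silicon-to-palladium exchange and so places divalent palladium on the arm-bearing α-carbon; this is needed because in 7 the ring CH2 across the ketone also has an alkyne within reach (that of the neighbouring arm, 6-exo), so the site of palladation cannot be left to the free ketone. The palladium enolate inserts its own alkyne syn (5-exo-dig), which forms the Cq–C bond and the tetrahydrofuran and leaves palladium on the methyl-bearing carbon cis to Cq. CO then inserts into the vinyl–palladium bond, and the acylpalladium, held over the regenerated ketone, acylates the remaining α-carbon through its enol in a 6-(enolendo)-exo-trig closure of ring A with loss of zerovalent palladium, which benzoquinone returns to divalent palladium. The closest known reaction types are the Pd(OAc)2-mediated cyclisation of silyl enol ethers onto tethered C–C multiple bonds through palladium enolates, the oxidative carbocyclisation–carbonylation of enallenes and enynes under divalent palladium with benzoquinone and CO, and the C-acylation of ketone enolates by acylpalladium in carbonylative α-arylation; their combination on one ketone is without precedent. Cq is set by axial bond formation on the enolate face that keeps the remote arm equatorial (the other outcome would serve equally, since that remote centre is planarised in step 7), and the new bridgehead CH is fixed relative to Cq because a three-atom bridge can only span the two α-carbons cis. The step needs syn addition to the alkyne, which the pre-formed palladium enolate (inner-sphere insertion) is meant to secure, and it needs alkyne and CO insertion to outrun β-hydride loss, which the intramolecular alkyne and the CO atmosphere favour. It also needs C- rather than O-acylation at the CH2 across the ketone, the only enolisable carbon in reach because the other ring CH2 lies next to the ketal; O-acylation to the enol lactone remains the open risk.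

Step 6
Reactants: 10 ring A annulation product
Product: 11 triketone (racemic bicyclo[3.3.1]non-3-ene-2,7,9-trione with 3-methyl; the C4–CH2–O–CH2–C5 tetrahydrofuran; (but-2-yn-1-yloxy)methyl on C8)
Conditions: 2 M HCl (aq), THF, 40 °C
Reagents that add atoms: water, O
Why: Acid hydrolysis of the remaining dioxolane; the tetrasubstituted enone and the non-enolisable β-diketone are stable to dilute acid, and the arm-bearing carbon, now α to a ketone, may epimerise without consequence because it is planarised in step 7.

Step 7
Reactants: 11 triketone; 8 carbon monoxide
Product: 13 bis-deoxy cage (15 with H in place of both OH; centrosymmetric), via trimethylsilyl enol ether 12 (not isolated)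
Conditions: TMSCl, Et3N, DMF, 80 °C; volatiles removed, pentane filtration; then Pd(OAc)2 (10 mol %), 1,4-benzoquinone (1.5 equiv), CO (1 atm), MeCN–DMSO (9:1), 4 Å MS, rt → 50 °C
Reagents that add atoms: carbon monoxide (8), [C-]#[O+]
Why: Proposed new method: the sequence of step 5 is repeated (closest known types: cyclisation of silyl enol ethers through palladium enolates, oxidative carbocyclisation–carbonylation, acylpalladium C-acylation of ketone enolates): silicon-to-palladium exchange on 12, syn 5-exo-dig insertion of the alkyne (second Cq and tetrahydrofuran), CO insertion and 6-(enolendo)-exo-trig acylation of the ring CH2 across the ketone (ring B). The new Cq–C bond must form on the face of ring C opposite ring A, the exo face of the bicyclo[3.3.1]nonane, because the other face is covered by the enone bridge and only there can a three-atom bridge span the two α-carbons diaxially while ring C keeps the chair held by the first bridge; the second bridgehead CH then follows as in step 5. Acylation at the bridgehead CH next to the new Cq is excluded because that carbon cannot enolise, and the silyl enol ether regioisomer towards the ring CH2 has neither an alkyne nor a β-hydrogen to react with and returns to 11.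

Step 8
Reactants: 13 bis-deoxy cage
Product: 15 target CNP0299498.2 (centrosymmetric dihydroxy cage), via bridgehead dilithio derivative 14 (not isolated)
Conditions: lithium 2,2,6,6-tetramethylpiperidide (3 equiv), THF, −78 °C; then 2-(phenylsulfonyl)-3-phenyloxaziridine (3 equiv), −78 → −40 °C; aq. NH4Cl
Reagents that add atoms: 2-(phenylsulfonyl)-3-phenyloxaziridine, O=S(=O)(c1ccccc1)N1OC1c1ccccc1
Why: The hindered lithium amide removes both bridgehead protons to give localised carbanions, each stabilised inductively and by chelation to its two flanking carbonyls (enolisation is geometrically impossible), and oxygen transfer from the N-sulfonyloxaziridine (enolate α-hydroxylation) installs both hydroxyls. A bridgehead carbanion cannot invert, so each OH takes the place of its H with retention and the relative configuration set in steps 5 and 7 is kept.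

## Compound list

1 | dimethyl succinylsuccinate (dimethyl 2,5-dihydroxycyclohexa-1,4-diene-1,4-dicarboxylate) | COC(=O)C1=C(O)CC(C(=O)OC)=C(O)C1 | starting material
2 | ethylene glycol | OCCO | starting material
3 | trans-dimethyl 1,4,9,12-tetraoxadispiro[4.2.4.2]tetradecane-6,13-dicarboxylate (meso) | COC(=O)[C@@H]1CC2(OCCO2)[C@@H](C(=O)OC)CC13OCCO3 | intermediate
4 | trans-6,13-bis(hydroxymethyl)-1,4,9,12-tetraoxadispiro[4.2.4.2]tetradecane (meso) | OC[C@@H]1CC2(OCCO2)[C@@H](CO)CC13OCCO3 | intermediate
5 | 1-bromobut-2-yne | CC#CCBr | starting material
6 | trans-6,13-bis[(but-2-yn-1-yloxy)methyl]-1,4,9,12-tetraoxadispiro[4.2.4.2]tetradecane (meso) | CC#CCOC[C@@H]1CC2(OCCO2)[C@@H](COCC#CC)CC13OCCO3 | intermediate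
7 | trans-6,9-bis[(but-2-yn-1-yloxy)methyl]-1,4-dioxaspiro[4.5]decan-8-one (racemic) | CC#CCOC[C@@H]1CC2(OCCO2)[C@@H](COCC#CC)CC1=O | intermediate
8 | carbon monoxide | [C-]#[O+] | starting material
9 | 6,9-bis[(but-2-yn-1-yloxy)methyl]-8-(trimethylsilyloxy)-1,4-dioxaspiro[4.5]dec-8-ene (racemic) | CC#CCOCC1=C(O[Si](C)(C)C)C[C@H](COCC#CC)C2(OCCO2)C1 | intermediate (not isolated)
10 | ring A annulation product: 3-methylbicyclo[3.3.1]non-3-ene-2,9-dione with C4–CH2–O–CH2–C5 tetrahydrofuran, C7 ethylene ketal and equatorial (but-2-yn-1-yloxy)methyl on C8 (racemic) | CC1=C2COC[C@]23C(=O)[C@H](C1=O)[C@H](COCC#CC)C4(OCCO4)C3 | intermediate
11 | triketone: 3-methylbicyclo[3.3.1]non-3-ene-2,7,9-trione with C4–CH2–O–CH2–C5 tetrahydrofuran and (but-2-yn-1-yloxy)methyl on C8 (racemic) | CC1=C2COC[C@]23C(=O)[C@H](C1=O)[C@H](COCC#CC)C(=O)C3 | intermediate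
12 | 7-(trimethylsilyloxy) enol ether of 11 (C7=C8 double bond; racemic) | CC1=C2COC[C@]23C(=O)[C@H](C1=O)C(COCC#CC)=C(O[Si](C)(C)C)C3 | intermediate (not isolated)
13 | bis-deoxy cage (15 with H in place of both OH; centrosymmetric) | CC1=C2COC[C@]23C(=O)[C@H](C1=O)[C@@]12COCC1=C(C)C(=O)[C@@H]3C2=O | intermediate
14 | bridgehead dilithio derivative of 13 | CC1=C2COC[C@]23C(=O)[C@]([Li])(C1=O)[C@@]12COCC1=C(C)C(=O)[C@]3([Li])C2=O | intermediate (not isolated)
15 | CNP0299498.2 (centrosymmetric dihydroxy cage) | CC1=C2COC[C@]23C(=O)[C@](O)(C1=O)[C@@]12COCC1=C(C)C(=O)[C@]3(O)C2=O | target

## Step count and least certain steps

Total step count: 8. Longest linear sequence: 8 steps (the route is linear from 1).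

**Step 5 (key step, proposed new method).**
- What may go wrong: the palladium enolate may be consumed by β-hydride or β-alkoxide elimination before it inserts the alkyne. The alkyne may instead be attacked from outside the metal (anti addition), which leaves palladium trans to Cq and out of reach of the ring. The acylpalladium may be captured at the enol oxygen, because the lactone ring is less strained than the bridged carbocycle.
- Fallback (known reaction types only; sets out from 7, comes back at 13): semi-hydrogenation of both alkynes of 7 (H2, Pd/CaCO3–Pb(OAc)2, quinoline) gives the bis[(Z)-but-2-enyl] ether F1. Thermodynamic silylation as in step 5 gives the more substituted trimethylsilyl enol ether F2. Cross-metathesis with methacrolein (second-generation Grubbs catalyst) converts both arms into (E)-2-methylbut-2-enal ethers, giving F3. Catalytic tetrabutylammonium difluorotriphenylsilicate releases the regiodefined enolate, which adds to its own enal (5-exo-trig Michael addition) and closes the tetrahydrofuran at Cq, giving the spiro aldehyde F4. DBU then closes the other α-carbon onto the aldehyde (aldol, the classical α,α′-annulation to a bicyclo[3.3.1]nonane), giving the ring A ketol F5. IBX in DMSO at 80 °C oxidises the carbinol and dehydrogenates the new ketone towards the only position open to it, giving the enone F6. Aqueous HCl removes the ketal to give the trione F7. A second DBU-mediated Michael–aldol sequence follows, in which the ring CH2 has no acceptor within reach and the first bridge directs the attack to the opposite face, and gives the cage ketol F8. IBX then gives 13. The alkene geometry problem disappears because each double bond is created inside its six-membered ring.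

**Step 7 (proposed new method).**
- What may go wrong: the failure modes of step 5 apply. In addition the closure must form the second bridge of a strained cage, so acylation at oxygen or protonation of the vinylpalladium may outrun C-acylation, and the silylation may also engage the enone.
- Fallback (known reaction types only; sets out from 11, comes back at 13): semi-hydrogenation (H2, Pd/CaCO3–Pb(OAc)2, quinoline) gives the (Z)-but-2-enyl ether F9. Cross-metathesis with methacrolein (second-generation Grubbs catalyst) gives the trione F7. DBU-mediated Michael–aldol annulation gives the cage ketol F8, and IBX gives 13.

**Step 8.**
- What may go wrong: deprotonation at the allylic ether CH2 (γ-position of the enones) may compete with bridgehead metalation. Oxygen transfer from the bulky oxaziridine to the hindered carbanions may be slow. The lithium alkoxide of each new α-ketol may undergo acyl shift or retro-Claisen cleavage.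
- Fallback (sets out from 13, comes back at 15): the dilithio species 14 is quenched with iodine, a small and fast electrophile, to give the bis(bridgehead iodide) F10. Bridgehead radicals generated with Bu3SnH in air-saturated toluene capture O2, and PPh3 reduces the hydroperoxides to 15. The C–O bonds then form under neutral radical conditions without an alkoxide intermediate.

**Step 4.**
- What may go wrong: hydrolysis may run on to the diketone, and acid may promote loss of butynol (β-elimination) from the β-alkoxy ketone.
- Fallback (sets out from 6, comes back at 7): part of 6 is hydrolysed exhaustively to the dione F11. F11 is then equilibrated with an equal amount of 6 (TsOH and 2 in catalytic amounts, dry CH2Cl2), so that the dioxolane is redistributed to 7 under equilibrium rather than kinetic control, and both symmetric partners are recycled.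

## Further compounds

F1 | step 5 | trans-6,9-bis{[(Z)-but-2-en-1-yloxy]methyl}-1,4-dioxaspiro[4.5]decan-8-one | C/C=C\COC[C@@H]1CC2(OCCO2)[C@@H](COC/C=C\C)CC1=O
F2 | step 5 | 6,9-bis{[(Z)-but-2-en-1-yloxy]methyl}-8-(trimethylsilyloxy)-1,4-dioxaspiro[4.5]dec-8-ene | C/C=C\COCC1=C(O[Si](C)(C)C)C[C@H](COC/C=C\C)C2(OCCO2)C1
F3 | step 5 | 6,9-bis{[(E)-3-methyl-4-oxobut-2-en-1-yloxy]methyl}-8-(trimethylsilyloxy)-1,4-dioxaspiro[4.5]dec-8-ene | O=C/C(C)=C/COCC1=C(O[Si](C)(C)C)C[C@H](COC/C=C(\C)C=O)C2(OCCO2)C1
F4 | step 5 | spiro-tetrahydrofuran aldehyde (Michael adduct; mixture at the two side-chain CH centres) | O=CC(C)C1COC[C@@]12CC3(OCCO3)[C@@H](COC/C=C(\C)C=O)CC2=O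
F5 | step 5 | ring A ketol (saturated ring A with secondary alcohol; mixture at the three carbons that are oxidised next) | CC1C2COC[C@]23C(=O)[C@H](C1O)[C@H](COC/C=C(\C)C=O)C4(OCCO4)C3
F6 | step 5 | analogue of 10 with an (E)-3-methyl-4-oxobut-2-enyl ether arm | CC1=C2COC[C@]23C(=O)[C@H](C1=O)[C@H](COC/C=C(\C)C=O)C4(OCCO4)C3
F7 | step 5 | analogue of 11 with an (E)-3-methyl-4-oxobut-2-enyl ether arm | CC1=C2COC[C@]23C(=O)[C@H](C1=O)[C@H](COC/C=C(\C)C=O)C(=O)C3
F8 | step 5 | cage ketol (ring B saturated with secondary alcohol; mixture at the three carbons that are oxidised next) | CC1=C2COC[C@]23C(=O)[C@H](C1=O)[C@@]12COCC1C(C)C(O)[C@@H]3C2=O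
F9 | step 7 | (Z)-but-2-enyl ether analogue of 11 | CC1=C2COC[C@]23C(=O)[C@H](C1=O)[C@H](COC/C=C\C)C(=O)C3
F10 | step 8 | bis(bridgehead iodide) of 13 | CC1=C2COC[C@]23C(=O)[C@](I)(C1=O)[C@@]12COCC1=C(C)C(=O)[C@]3(I)C2=O
F11 | step 4 | trans-2,5-bis[(but-2-yn-1-yloxy)methyl]cyclohexane-1,4-dione | CC#CCOC[C@@H]1CC(=O)[C@@H](COCC#CC)CC1=O
A1 | alternative 1 | dimethyl (S)-malate | COC(=O)C[C@H](O)C(=O)OC
A2 | alternative 1 | dimethyl 3,6-dihydroxysuccinylsuccinate (dienol form) | COC(=O)C1=C(O)[C@@H](O)C(C(=O)OC)=C(O)[C@H]1O
A3 | alternative 2 | ring-C diketone with two 3-chloro enone arms (bis(3-chloro enone); CH centres and alkene geometry unspecified) | O=C1C(COCc2ccccc2)[C@](OCOC)(C(=O)C(C)=C(Cl)COCOC)C(=O)C(COCc2ccccc2)[C@@]1(OCOC)C(=O)C(C)=C(Cl)COCOC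
A4 | alternative 2 | fully protected cage lacking the two ether ring closures | CC1=C(COCOC)[C@]2(COCc3ccccc3)C(=O)[C@](OCOC)(C1=O)[C@@]4(COCc5ccccc5)C(COCOC)=C(C)C(=O)[C@]2(OCOC)C4=O
A5 | alternative 3 | bis(enol lactone) (centrosymmetric) | CC1=C2COC[C@]23C(OC1=O)=C[C@@]14COCC1=C(C)C(=O)OC4=C3
A6 | alternative 3 | bis-deoxy cage (identical with 13) | CC1=C2COC[C@]23C(=O)[C@H](C1=O)[C@@]12COCC1=C(C)C(=O)[C@@H]3C2=O
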